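Watch the second substrate.

in all of them: free catalyst 0.5 mol%
- oak: starting material 0.53 M; second substrate 1.4 equiv; coupling partner 0.90 equiv; run made earlier
- larch: starting material 0.53 M; second substrate 2.2 equiv; coupling partner 0.90 equiv; run made earlier
- cedar: starting material 0.80 M; second substrate 1 equiv; coupling partner 0.90 equiv; run made earlier
- flask: starting material 0.53 M; second substrate 1.00 equiv; coupling partner 0.900 equiv

| run | time / h | target / % |
|---|---|---|
| oak | 2.50 | 3.3 |
| oak | 4.00 | 1.9 |
| oak | 6.00 | 0.3 |
| oak | 10.0 | 3.5 |
| oak | 20.0 | 5.5 |
| oak | 30.0 | 5.9 |
| larch | 2.00 | 0 |
| larch | 6.00 | 1.6 |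
| larch | 10.0 | 1.8 |
| larch | 15.0 | 2.1 |
| larch | 25.0 | 2.8 |
| larch | 30.0 | 1.7 |
| cedar | 2.50 | 3.3 |
| cedar | 8.00 | 5.8 |
| cedar | 15.0 | 9.3 |
| cedar | 20.0 | 8.8 |
| cedar | 30.0 | 12.7 |

(readings scatter by 1 percentage point)



1. apparent order in coupling partner when 5.0% of the starting material are converted (percent change of the rate of making target for one percent more coupling partner charged)
2. apparent order in second substrate when 5.0% of the starting material are converted (percent change of the rate of making target for one percent more second substrate charged)

I read the table from the bottom of each run, where the target has had the longest to gather. Oak and larch differ in one charge, 1.4 equiv against 2.2 equiv of second substrate. Their last two readings, summed, stand in a ratio of 2.53, with oak ahead, so more [second substrate] gives less target: substrate inhibition. I take that ratio of readings as a ratio of rates. The logarithm of the larch-to-oak reading ratio over the logarithm of the larch-to-oak charge ratio gives the read order, −2.06. It is a rough reading, since the scatter is 1 percentage point on larch values near 2.25%. Cedar, at 1 equiv, ends at 12.7%, above oak and larch, but its [starting material] and [coupling partner] differ too. Oak and larch share one [coupling partner], and cedar raises it together with [starting material], so I commit to −2.06 for second substrate and to no number for coupling partner.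

The forecast gives −1 for second substrate, within −2 to −0.3, and 1.2 for coupling partner, within 0.5 to 2. Its grounds: “This is inhibition, probably the substrate tying up the catalyst.”

The simulation of the flask gives −1.9 for second substrate and 4.0 for coupling partner, from this scheme:

    starting material + free catalyst ⇌ catalyst intermediate A (K = 1.40 M⁻¹, k = 23.4 M⁻¹ h⁻¹)
    coupling partner + catalyst intermediate A → free catalyst + target (k = 10.8 M⁻¹ h⁻¹)
    second substrate + free catalyst ⇌ catalyst intermediate B (K = 94.0 M⁻¹, k = 30.3 M⁻¹ h⁻¹)
    coupling partner + catalyst intermediate B → free catalyst + second product (k = 46.8 M⁻¹ h⁻¹)
    catalyst intermediate B → spent catalyst (k = 0.132 h⁻¹)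

Read between oak and larch, −2.06 remains a reading with the scatter above, taken at other charges than the flask's −1.9. The turning of second substrate + free catalyst into catalyst intermediate B, both ways, has the largest single effect on the flask's order : in the run of the flask without it, the order goes from −1.9 to 0.

(The earlier runs and the new flask are simulated with constants of no real substance.)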